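**Strategy**

The dihydrofuran ring is read as a contracted pyran. Benzofuran C2, which carries O1 and the branched three-carbon alkenyl group trans to the C3 oxygen, is the former C3 of a trans-2,2-dimethylchroman-3,4-diol. In one operation, activation of that chroman C3 hydroxyl lets the ring oxygen move from the gem-dimethyl carbon to C3 with inversion. This forms the O1–C2 bond, closes the five-membered ring, fixes the trans C2/C3 relationship and expels the old chroman C2 as the isopropenyl group. The precursor is the enantiopure 6-acetylchroman with a free 3-hydroxyl and a 4-silyl ether, obtained by catalytic asymmetric epoxidation of the chromene and trans hydrolysis.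

Key step: step 6

Remark on the chemistry: the facial sense of the (S,S)-salen manganese catalyst and of the (R,R)-TsDPEN ruthenium catalyst is assumed to follow their established behaviour with 6-acceptor-substituted 2,2-dimethylchromenes and with aryl methyl ketones.

**Route**

Step 1
Reactants: 1 1-(4-hydroxyphenyl)ethanone; 2 3-chloro-3-methylbut-1-yne
Product: 3 1-{4-[(2-methylbut-3-yn-2-yl)oxy]phenyl}ethanone
Conditions: K2CO3, KI (cat.), CuI (cat.), acetone, reflux
Reagents that add atoms: none
Why: Copper-assisted Williamson-type O-alkylation of the phenoxide by the tertiary propargylic chloride should give the aryl 1,1-dimethylpropargyl ether, the acetyl group making the phenol acidic enough for K2CO3; no stereocentre is formed.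

Step 2
Reactants: 3 1-{4-[(2-methylbut-3-yn-2-yl)oxy]phenyl}ethanone
Product: 6 1-(2,2-dimethyl-2H-chromen-6-yl)ethanone, via allenylphenol 4 (not isolated), via ortho-quinone methide 5 (not isolated)
Conditions: 1,2-dichlorobenzene, 180 °C
Reagents that add atoms: none
Why: Aromatic propargyl Claisen rearrangement gives the ortho-allenylphenol 4, whose 1,5-hydrogen shift to quinone methide 5 and oxa-6π electrocyclisation close the 2,2-dimethylpyran ring; the two ortho positions are equivalent, so a single chromene should form.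

Step 3
Reactants: 6 1-(2,2-dimethyl-2H-chromen-6-yl)ethanone
Product: 7 1-[(1aS,7bS)-2,2-dimethyl-1a,7b-dihydro-2H-oxireno[2,3-c]chromen-6-yl]ethanone (the (3S,4S)-epoxide in chroman numbering)
Conditions: (S,S)-(salen)MnCl [salen = N,N'-bis(3,5-di-tert-butylsalicylidene)cyclohexane-1,2-diaminate] (cat.), 4-phenylpyridine N-oxide (cat.), aq. NaOCl (pH 11.3, Na2HPO4), CH2Cl2, 0 °C
Reagents that add atoms: sodium hypochlorite, [Na+].[O-]Cl
Why: Jacobsen epoxidation, in which the oxo-manganese salen species transfers oxygen to the cis-disubstituted, aryl-conjugated C3=C4 bond by side-on approach and the (S,S) ligand should select the face leading to the (3S,4S)-epoxide; the cold biphasic medium keeps the methyl ketone away from haloform cleavage.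

Step 4
Reactants: 7 1-[(1aS,7bS)-2,2-dimethyl-1a,7b-dihydro-2H-oxireno[2,3-c]chromen-6-yl]ethanone
Product: 8 1-[(3S,4R)-3,4-dihydroxy-2,2-dimethyl-3,4-dihydro-2H-chromen-6-yl]ethanone
Conditions: HClO4 (cat.), THF/H2O, 0 °C to rt
Reagents that add atoms: water, O
Why: Acid-catalysed epoxide hydrolysis, in which water opens the protonated epoxide at the benzylic C4 with inversion (the acetyl group para to the ring oxygen disfavours a free cation) while C3 is untouched, so the trans (3S,4R)-diol should result.

Step 5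
Reactants: 8 1-[(3S,4R)-3,4-dihydroxy-2,2-dimethyl-3,4-dihydro-2H-chromen-6-yl]ethanone
Product: 9 1-[(3S,4R)-4-{[tert-butyl(dimethyl)silyl]oxy}-3-hydroxy-2,2-dimethyl-3,4-dihydro-2H-chromen-6-yl]ethanone
Conditions: TBSCl (1.05 equiv), imidazole, DMF, 0 °C
Reagents that add atoms: tert-butyl(chloro)dimethylsilane, CC(C)(C)[Si](C)(C)Cl
Why: Silyl ether formation under steric control, since the benzylic C4 hydroxyl reacts with TBSCl/imidazole whereas the C3 hydroxyl, flanked by the gem-dimethyl carbon, is neopentyl-like and should stay free when the reagent is limited.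

Step 6
Reactants: 9 1-[(3S,4R)-4-{[tert-butyl(dimethyl)silyl]oxy}-3-hydroxy-2,2-dimethyl-3,4-dihydro-2H-chromen-6-yl]ethanone
Product: 11 1-[(2S,3R)-3-{[tert-butyl(dimethyl)silyl]oxy}-2-(prop-1-en-2-yl)-2,3-dihydro-1-benzofuran-5-yl]ethanone, via chromanyl triflate 10 (not isolated)
Conditions: Tf2O (1.1 equiv), 2,6-di-tert-butylpyridine (3 equiv), CH2Cl2, −78 °C to rt
Reagents that add atoms: none
Why: Tf2O converts the hindered C3 hydroxyl into triflate 10, whose C3–O bond is equatorial in the trans-diequatorial half-chair (an axial C4 silyloxy group would clash with the axial C2 methyl) and therefore antiperiplanar to the O1–C2 ring bond. O1 displaces the triflate from the rear in a 3-exo-tet closure (this O1–C3 bond is also the one that closes the five-membered ring) to an aryl-bridged oxiranium ion; its O1–CMe2 bond then breaks at the tertiary carbon while the hindered pyridine removes a methyl proton, so the dihydrofuran arises by a 1,2-oxygen shift and the expelled carbon emerges as the isopropenyl group. The closest known reaction type is the solvolytic ring contraction of 2,2-dimethylchroman-3-yl sulfonates to 2-isopropenyl-2,3-dihydrobenzofurans, which is also seen with equatorial pyranoside 2-triflates. The new C2 stereocentre (benzofuran numbering) is set by the substrate through SN2 inversion at the former C3, while the former C4 is untouched, so the trans chromanol should give the (2S,3R)-trans product. The step needs oxygen participation to win over aryl migration, simple elimination and enol triflation of the acetyl group; this is secured by the antiperiplanar alignment, the tertiary character of the departing carbon, the non-bridging silyl ether, low-temperature triflation with only a slight excess of Tf2O, and the non-nucleophilic base.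

Step 7
Reactants: 11 1-[(2S,3R)-3-{[tert-butyl(dimethyl)silyl]oxy}-2-(prop-1-en-2-yl)-2,3-dihydro-1-benzofuran-5-yl]ethanone
Product: 12 (1R)-1-[(2S,3R)-3-{[tert-butyl(dimethyl)silyl]oxy}-2-(prop-1-en-2-yl)-2,3-dihydro-1-benzofuran-5-yl]ethanol
Conditions: RuCl[(R,R)-TsDPEN](p-cymene) [TsDPEN = N-tosyl-1,2-diphenylethane-1,2-diaminate] (cat.), HCO2H/Et3N (5:2), EtOAc, rt
Reagents that add atoms: none
Why: Noyori asymmetric transfer hydrogenation, in which the (R,R)-TsDPEN ruthenium hydride delivers hydride to the Si face of the aryl methyl ketone through the six-membered outer-sphere transition state with its CH/π contact to the arene, so the (R)-carbinol is set under catalyst control while the isopropenyl group and the silyl ether are left alone because no borane is present.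

Step 8
Reactants: 12 (1R)-1-[(2S,3R)-3-{[tert-butyl(dimethyl)silyl]oxy}-2-(prop-1-en-2-yl)-2,3-dihydro-1-benzofuran-5-yl]ethanol
Product: 13 (1R)-1-[(2S,3R)-3-{[tert-butyl(dimethyl)silyl]oxy}-2-(prop-1-en-2-yl)-2,3-dihydro-1-benzofuran-5-yl]ethyl (2E)-2-methylbut-2-enoate
Conditions: tiglic acid, EDC·HCl, DMAP, CH2Cl2, 0 °C to rt
Reagents that add atoms: (2E)-2-methylbut-2-enoic acid (tiglic acid), C/C=C(\C)C(=O)O
Why: Steglich esterification (carbodiimide activation with DMAP acyl transfer) acylates the carbinol oxygen without touching its C–O bond, so the (R) centre is retained, and the neutral conditions avoid both deconjugation of the tigloyl unit and ionisation of the para-alkoxybenzylic position.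

Step 9
Reactants: 13 (1R)-1-[(2S,3R)-3-{[tert-butyl(dimethyl)silyl]oxy}-2-(prop-1-en-2-yl)-2,3-dihydro-1-benzofuran-5-yl]ethyl (2E)-2-methylbut-2-enoate
Product: 15 (1R)-1-[(2S,3R)-3-acetoxy-2-(prop-1-en-2-yl)-2,3-dihydro-1-benzofuran-5-yl]ethyl (2E)-2-methylbut-2-enoate, via C3 alcohol 14 (not isolated)
Conditions: TBAF, AcOH (1:1), THF, 0 °C to rt; then Et3N, Ac2O, DMAP (cat.), 0 °C to rt
Reagents that add atoms: acetic anhydride, CC(=O)OC(C)=O
Why: Fluoride-induced desilylation, buffered with acetic acid to protect the esters, frees the C3 hydroxyl, which is then acetylated in the same flask by DMAP-catalysed acyl transfer with retention at C3.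

Step 10
Reactants: 15 (1R)-1-[(2S,3R)-3-acetoxy-2-(prop-1-en-2-yl)-2,3-dihydro-1-benzofuran-5-yl]ethyl (2E)-2-methylbut-2-enoate
Product: 16 (1R)-1-[(2S,3R)-3-acetoxy-2-(3-hydroxyprop-1-en-2-yl)-2,3-dihydro-1-benzofuran-5-yl]ethyl (2E)-2-methylbut-2-enoate
Conditions: SeO2 (cat.), t-BuOOH, CH2Cl2, rt
Reagents that add atoms: tert-butyl hydroperoxide, CC(C)(C)OO (source of the new oxygen); selenium dioxide, O=[Se]=O (catalytic oxygen carrier)
Why: Selenium dioxide allylic hydroxylation (ene reaction at the 1,1-disubstituted alkene, then 2,3-sigmatropic shift of the allylseleninic acid) should oxidise the isopropenyl methyl group, since a methyl group reacts before the ring methine and the electron-poor tigloyl alkene is a poor ene partner, while the room-temperature catalytic conditions spare the benzylic esters; any enal already formed is the target itself and is carried along.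

Step 11
Reactants: 16 (1R)-1-[(2S,3R)-3-acetoxy-2-(3-hydroxyprop-1-en-2-yl)-2,3-dihydro-1-benzofuran-5-yl]ethyl (2E)-2-methylbut-2-enoate
Product: 17 (1R)-1-[(2S,3R)-3-acetoxy-2-(3-oxoprop-1-en-2-yl)-2,3-dihydro-1-benzofuran-5-yl]ethyl (2E)-2-methylbut-2-enoate
Conditions: MnO2 (activated, excess), CH2Cl2, rt
Reagents that add atoms: none
Why: MnO2 oxidation of the allylic primary alcohol should give the 2-substituted acrolein selectively under neutral conditions, with no effect on the esters or the stereocentres.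

**Compound list**

1 | 1-(4-hydroxyphenyl)ethanone | CC(=O)c1ccc(O)cc1 | starting material
2 | 3-chloro-3-methylbut-1-yne | CC(C)(Cl)C#C | starting material
3 | 1-{4-[(2-methylbut-3-yn-2-yl)oxy]phenyl}ethanone | CC(=O)c1ccc(OC(C)(C)C#C)cc1 | intermediate
4 | 1-[4-hydroxy-3-(3-methylbuta-1,2-dien-1-yl)phenyl]ethanone | CC(=O)c1ccc(O)c(C=C=C(C)C)c1 | intermediate
5 | 4-acetyl-6-(3-methylbut-2-en-1-ylidene)cyclohexa-2,4-dien-1-one | CC(=O)C1=CC(=CC=C(C)C)C(=O)C=C1 | intermediate
6 | 1-(2,2-dimethyl-2H-chromen-6-yl)ethanone | CC(=O)c1ccc2OC(C)(C)C=Cc2c1 | intermediate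
7 | 1-[(1aS,7bS)-2,2-dimethyl-1a,7b-dihydro-2H-oxireno[2,3-c]chromen-6-yl]ethanone | CC(=O)c1ccc2OC(C)(C)[C@H]3O[C@H]3c2c1 | intermediate
8 | 1-[(3S,4R)-3,4-dihydroxy-2,2-dimethyl-3,4-dihydro-2H-chromen-6-yl]ethanone | CC(=O)c1ccc2OC(C)(C)[C@@H](O)[C@H](O)c2c1 | intermediate
9 | 1-[(3S,4R)-4-{[tert-butyl(dimethyl)silyl]oxy}-3-hydroxy-2,2-dimethyl-3,4-dihydro-2H-chromen-6-yl]ethanone | CC(=O)c1ccc2OC(C)(C)[C@@H](O)[C@H](O[Si](C)(C)C(C)(C)C)c2c1 | intermediate
10 | (3S,4R)-6-acetyl-4-{[tert-butyl(dimethyl)silyl]oxy}-2,2-dimethyl-3,4-dihydro-2H-chromen-3-yl trifluoromethanesulfonate | CC(=O)c1ccc2OC(C)(C)[C@@H](OS(=O)(=O)C(F)(F)F)[C@H](O[Si](C)(C)C(C)(C)C)c2c1 | intermediate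
11 | 1-[(2S,3R)-3-{[tert-butyl(dimethyl)silyl]oxy}-2-(prop-1-en-2-yl)-2,3-dihydro-1-benzofuran-5-yl]ethanone | C=C(C)[C@@H]1Oc2ccc(C(C)=O)cc2[C@H]1O[Si](C)(C)C(C)(C)C | intermediate
12 | (1R)-1-[(2S,3R)-3-{[tert-butyl(dimethyl)silyl]oxy}-2-(prop-1-en-2-yl)-2,3-dihydro-1-benzofuran-5-yl]ethanol | C=C(C)[C@@H]1Oc2ccc([C@@H](C)O)cc2[C@H]1O[Si](C)(C)C(C)(C)C | intermediate
13 | (1R)-1-[(2S,3R)-3-{[tert-butyl(dimethyl)silyl]oxy}-2-(prop-1-en-2-yl)-2,3-dihydro-1-benzofuran-5-yl]ethyl (2E)-2-methylbut-2-enoate | C=C(C)[C@@H]1Oc2ccc([C@@H](C)OC(=O)/C(C)=C/C)cc2[C@H]1O[Si](C)(C)C(C)(C)C | intermediate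
14 | (1R)-1-[(2S,3R)-3-hydroxy-2-(prop-1-en-2-yl)-2,3-dihydro-1-benzofuran-5-yl]ethyl (2E)-2-methylbut-2-enoate | C=C(C)[C@@H]1Oc2ccc([C@@H](C)OC(=O)/C(C)=C/C)cc2[C@H]1O | intermediate
15 | (1R)-1-[(2S,3R)-3-acetoxy-2-(prop-1-en-2-yl)-2,3-dihydro-1-benzofuran-5-yl]ethyl (2E)-2-methylbut-2-enoate | C=C(C)[C@@H]1Oc2ccc([C@@H](C)OC(=O)/C(C)=C/C)cc2[C@H]1OC(C)=O | intermediate
16 | (1R)-1-[(2S,3R)-3-acetoxy-2-(3-hydroxyprop-1-en-2-yl)-2,3-dihydro-1-benzofuran-5-yl]ethyl (2E)-2-methylbut-2-enoate | C=C(CO)[C@@H]1Oc2ccc([C@@H](C)OC(=O)/C(C)=C/C)cc2[C@H]1OC(C)=O | intermediate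
17 | (1R)-1-[(2S,3R)-3-acetoxy-2-(3-oxoprop-1-en-2-yl)-2,3-dihydro-1-benzofuran-5-yl]ethyl (2E)-2-methylbut-2-enoate | C=C(C=O)[C@@H]1Oc2ccc([C@@H](C)OC(=O)/C(C)=C/C)cc2[C@H]1OC(C)=O | target

**Step count and risks**

Total step count: 11. Longest linear sequence: 11 steps (from 1 to 17; 2 enters in step 1).

Steps most likely to fail:

Step 6. Ionisation of the triflate with oxygen participation may be too slow, because the ring oxygen is deactivated by the para acetyl group; enol triflation of the methyl ketone, aryl migration toward the silyloxy-bearing carbon, or simple elimination could then take over. The fallback changes the order of events so that the shift runs on an electron-rich arene without an enolisable ketone. From 9, transfer hydrogenation with RuCl[(R,R)-TsDPEN](p-cymene) and HCO2H/Et3N should give (1R)-1-[(3S,4R)-4-{[tert-butyl(dimethyl)silyl]oxy}-3-hydroxy-2,2-dimethyl-3,4-dihydro-2H-chromen-6-yl]ethanol F1. Steglich esterification with tiglic acid, which should touch only the unhindered benzylic carbinol and not the shielded C3 hydroxyl, gives (1R)-1-[(3S,4R)-4-{[tert-butyl(dimethyl)silyl]oxy}-3-hydroxy-2,2-dimethyl-3,4-dihydro-2H-chromen-6-yl]ethyl (2E)-2-methylbut-2-enoate F2. Tf2O and 2,6-di-tert-butylpyridine then form in the flask (1R)-1-[(3S,4R)-4-{[tert-butyl(dimethyl)silyl]oxy}-2,2-dimethyl-3-{[(trifluoromethyl)sulfonyl]oxy}-3,4-dihydro-2H-chromen-6-yl]ethyl (2E)-2-methylbut-2-enoate F3, which should contract by the same 1,2-oxygen shift and come back to the route at 13.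

Step 10. The ene reaction of selenium dioxide may be unselective (attack at the tigloyl methyl groups or at the ring methine), or selenous acid may ionise the benzylic esters, with loss of acetic acid and aromatisation to the benzofuran. The fallback reaches the aldehyde through a halide and uses no stoichiometric selenium oxidant. From 15, allylic chlorination with N-chlorosuccinimide and catalytic PhSeCl in CH2Cl2 should give (1R)-1-[(2S,3R)-3-acetoxy-2-(3-chloroprop-1-en-2-yl)-2,3-dihydro-1-benzofuran-5-yl]ethyl (2E)-2-methylbut-2-enoate F4. Kornblum-type oxidation of this allylic chloride with N-methylmorpholine N-oxide and catalytic NaI in MeCN at rt would lead directly to 17, bypassing 16.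

Step 5. The silylation may discriminate poorly between the two secondary hydroxyls, or run on to the bis-silyl ether. The fallback uses a tin template instead of plain steric control. From 8, Bu2SnO in refluxing toluene with removal of water should give the dibutylstannylene acetal 1-[(3S,4R)-3,4-(dibutylstannanediyldioxy)-2,2-dimethyl-3,4-dihydro-2H-chromen-6-yl]ethanone F5, in which the less hindered and more acidic benzylic oxygen is the activated one. Treatment with TBSCl in CHCl3 at rt, followed by aqueous work-up, then returns to the route at 9.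

**Further compounds**

F1 | step 6 | (1R)-1-[(3S,4R)-4-{[tert-butyl(dimethyl)silyl]oxy}-3-hydroxy-2,2-dimethyl-3,4-dihydro-2H-chromen-6-yl]ethanol | C[C@@H](O)c1ccc2OC(C)(C)[C@@H](O)[C@H](O[Si](C)(C)C(C)(C)C)c2c1
F2 | step 6 | (1R)-1-[(3S,4R)-4-{[tert-butyl(dimethyl)silyl]oxy}-3-hydroxy-2,2-dimethyl-3,4-dihydro-2H-chromen-6-yl]ethyl (2E)-2-methylbut-2-enoate | C/C=C(\C)C(=O)O[C@H](C)c1ccc2OC(C)(C)[C@@H](O)[C@H](O[Si](C)(C)C(C)(C)C)c2c1
F3 | step 6 | (1R)-1-[(3S,4R)-4-{[tert-butyl(dimethyl)silyl]oxy}-2,2-dimethyl-3-{[(trifluoromethyl)sulfonyl]oxy}-3,4-dihydro-2H-chromen-6-yl]ethyl (2E)-2-methylbut-2-enoate | C/C=C(\C)C(=O)O[C@H](C)c1ccc2OC(C)(C)[C@@H](OS(=O)(=O)C(F)(F)F)[C@H](O[Si](C)(C)C(C)(C)C)c2c1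
F4 | step 10 | (1R)-1-[(2S,3R)-3-acetoxy-2-(3-chloroprop-1-en-2-yl)-2,3-dihydro-1-benzofuran-5-yl]ethyl (2E)-2-methylbut-2-enoate | C=C(CCl)[C@@H]1Oc2ccc([C@@H](C)OC(=O)/C(C)=C/C)cc2[C@H]1OC(C)=O
F5 | step 5 | 1-[(3S,4R)-3,4-(dibutylstannanediyldioxy)-2,2-dimethyl-3,4-dihydro-2H-chromen-6-yl]ethanone (dibutylstannylene acetal of 8) | CC(=O)c1ccc2OC(C)(C)[C@H]3O[Sn](CCCC)(CCCC)O[C@@H]3c2c1
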